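**Retrosynthetic overview**
- Last bond: the depside ester C–O, between 5-formyl-2,4-dihydroxy-3,6-dimethylbenzoic acid and methyl 4-hydroxy-2-methoxy-3,5,6-trimethylbenzoate (TFAA esterification).
- Both halves come from one intermediate, the C5-(1,3-dithian-2-yl) derivative of atraric acid. Dithiane hydrolysis gives the CHO of the acid half; Raney nickel desulfurisation turns the same carbon into the third C-methyl of the phenol half.
- Key C–C bond: aryl C5–C2 of the dithiane, made by a Gassman [2,3]-sigmatropic shift of an aryloxysulfonium ylide. The dithiane carbon acts as a formyl anion equivalent and is joined to the phenol ortho carbon; both carbons are nucleophilic by nature, and NCS supplies the oxidation.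
- No ring is formed: both benzene rings come ready-made from atraric acid.

Assumption: the target SMILES has no stereocentre or stereogenic axis, so the compound is achiral and no stereocontrol is needed.

**Step 1**
Reactants: 1 methyl 2,4-dihydroxy-3,6-dimethylbenzoate (atraric acid); 2 1,3-dithiane
Product: 5 methyl 5-(1,3-dithian-2-yl)-2,4-dihydroxy-3,6-dimethylbenzoate, via succinimidosulfonium salt 3 (not isolated), via aryloxysulfonium salt 4 (not isolated)
Conditions: 2 (1.1 equiv), NCS (1.1 equiv), CH2Cl2, −70 °C; then 1; then Et3N, −70 °C → rt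
Reagents that add atoms: none
Why: Gassman ortho-functionalisation of a phenol: the free 4-OH attacks 3 to give 4, Et3N forms the ylide at dithiane C2 (a formyl anion equivalent), and a [2,3]-sigmatropic (Sommelet–Hauser-type) shift joins it to C5, the only unsubstituted ortho carbon, before rearomatisation; the ester-chelated 2-OH has no free ortho position.

**Step 2**
Reactants: 5 methyl 5-(1,3-dithian-2-yl)-2,4-dihydroxy-3,6-dimethylbenzoate
Product: 6 methyl 5-formyl-2,4-dihydroxy-3,6-dimethylbenzoate
Conditions: HgO, BF3·OEt2, THF/H2O, rt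
Reagents that add atoms: water O
Why: Hg(II)-assisted dithioacetal hydrolysis unmasks the aldehyde; the ring is fully substituted, so no aryl mercuration can occur, and the ester and phenols are inert.

**Step 3**
Reactants: 6 methyl 5-formyl-2,4-dihydroxy-3,6-dimethylbenzoate
Product: 7 5-formyl-2,4-dihydroxy-3,6-dimethylbenzoic acid
Conditions: conc. H2SO4, 0 °C → rt; then ice/H2O
Reagents that add atoms: water O
Why: Acylium-ion (AAC1) hydrolysis of a 2,6-disubstituted, electron-rich benzoate, which resists saponification; the cold quench limits decarboxylation, and the aldehyde cannot condense because no ring position is free.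

**Step 4**
Reactants: 5 methyl 5-(1,3-dithian-2-yl)-2,4-dihydroxy-3,6-dimethylbenzoate
Product: 9 methyl 4-(benzyloxy)-5-(1,3-dithian-2-yl)-2-methoxy-3,6-dimethylbenzoate, via mono-benzyl ether 8 (not isolated)
Conditions: BnBr (1.05 equiv), K2CO3, DMF, rt; then MeI (2 equiv), 40 °C
Reagents that add atoms: benzyl bromide BrCc1ccccc1; iodomethane CI
Why: Sequential Williamson etherification in order of phenol reactivity: the non-chelated 4-OH is benzylated first at rt, then the ester-chelated 2-OH is methylated on warming, with phenoxide O-alkylation much faster than S-alkylation of the dithiane.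

**Step 5**
Reactants: 9 methyl 4-(benzyloxy)-5-(1,3-dithian-2-yl)-2-methoxy-3,6-dimethylbenzoate
Product: 10 methyl 4-hydroxy-2-methoxy-3,5,6-trimethylbenzoate
Conditions: Raney Ni (W-2, excess), H2 (1 atm), EtOH, reflux
Reagents that add atoms: none
Why: Raney nickel hydrogenolysis (Mozingo desulfurisation) reduces the dithiane carbon to the third C-methyl and cleaves the benzyl ether in the same operation; the methyl ester and aryl methyl ether are inert.

**Step 6**
Reactants: 7 5-formyl-2,4-dihydroxy-3,6-dimethylbenzoic acid; 10 methyl 4-hydroxy-2-methoxy-3,5,6-trimethylbenzoate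
Product: 11 methyl 4-[(5-formyl-2,4-dihydroxy-3,6-dimethylbenzoyl)oxy]-2-methoxy-3,5,6-trimethylbenzoate (target)
Conditions: (CF3CO)2O, toluene, rt; aq NaHCO3 work-up
Reagents that add atoms: none
Why: TFAA-mediated depside esterification via the mixed anhydride/acylium of the hindered acid: both phenols of 7 are chelated (to CO2H and CHO) and poorly nucleophilic, so the non-chelated OH of 10 is acylated, and any trifluoroacetates are cleaved in the bicarbonate work-up.

**Compound list**
1 | methyl 2,4-dihydroxy-3,6-dimethylbenzoate (atraric acid) | COC(=O)c1c(C)cc(O)c(C)c1O | starting material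
2 | 1,3-dithiane | C1CSCSC1 | starting material
3 | 1-(2,5-dioxopyrrolidin-1-yl)-1,3-dithian-1-ium chloride | O=C1CCC(=O)N1[S+]1CCCSC1.[Cl-] | intermediate
4 | 1-[3-hydroxy-4-(methoxycarbonyl)-2,5-dimethylphenoxy]-1,3-dithian-1-ium chloride | COC(=O)c1c(C)cc(O[S+]2CCCSC2)c(C)c1O.[Cl-] | intermediate
5 | methyl 5-(1,3-dithian-2-yl)-2,4-dihydroxy-3,6-dimethylbenzoate | COC(=O)c1c(C)c(C2SCCCS2)c(O)c(C)c1O | intermediate
6 | methyl 5-formyl-2,4-dihydroxy-3,6-dimethylbenzoate | COC(=O)c1c(C)c(C=O)c(O)c(C)c1O | intermediate
7 | 5-formyl-2,4-dihydroxy-3,6-dimethylbenzoic acid | OC(=O)c1c(C)c(C=O)c(O)c(C)c1O | intermediate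
8 | methyl 4-(benzyloxy)-5-(1,3-dithian-2-yl)-2-hydroxy-3,6-dimethylbenzoate | COC(=O)c1c(C)c(C2SCCCS2)c(OCc2ccccc2)c(C)c1O | intermediate
9 | methyl 4-(benzyloxy)-5-(1,3-dithian-2-yl)-2-methoxy-3,6-dimethylbenzoate | COC(=O)c1c(C)c(C2SCCCS2)c(OCc2ccccc2)c(C)c1OC | intermediate
10 | methyl 4-hydroxy-2-methoxy-3,5,6-trimethylbenzoate | COC(=O)c1c(C)c(C)c(O)c(C)c1OC | intermediate
11 | methyl 4-[(5-formyl-2,4-dihydroxy-3,6-dimethylbenzoyl)oxy]-2-methoxy-3,5,6-trimethylbenzoate | COC(=O)c1c(C)c(C)c(OC(=O)c2c(C)c(C=O)c(O)c(C)c2O)c(C)c1OC | target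

**Total step count:** 6
**Longest linear sequence:** 4 steps (1 → 5 → 6 → 7 → 11; the branch 1 → 5 → 9 → 10 → 11 is also 4)

**Three steps most likely to fail**

Step 1 (ring chlorination of the electron-rich resorcinol, or a poor yield in the ylide shift). The fallback sets out from 1 and moves the formyl anion equivalent to a palladium cross-coupling. Bromination at C5 (NBS, MeCN, 0 °C) gives methyl 5-bromo-2,4-dihydroxy-3,6-dimethylbenzoate F1. Protection of both phenols (MOMCl, NaH, DMF) gives methyl 5-bromo-2,4-bis(methoxymethoxy)-3,6-dimethylbenzoate F2. Coupling with nitromethane as the formyl anion equivalent (Pd2(dba)3, XPhos, Cs2CO3, MeNO2/dioxane, 70 °C) gives methyl 2,4-bis(methoxymethoxy)-3,6-dimethyl-5-(nitromethyl)benzoate F3. A Nef reaction (NaOMe, MeOH; then H2SO4/MeOH, −30 °C; then aq HCl) forms the aldehyde and removes the MOM groups, which comes back to the route at 6. Compound 5 for the phenol branch is then made from 6 with propane-1,3-dithiol and BF3·OEt2.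

Step 4 (selectivity between the hindered 4-OH and the chelated 2-OH, or S-alkylation of the dithiane). The fallback sets out from 5 and removes sulfur before any alkylation. Raney Ni in EtOH gives methyl 2,4-dihydroxy-3,5,6-trimethylbenzoate F4. Benzylation of the non-chelated 4-OH (BnBr, K2CO3, acetone) gives methyl 4-(benzyloxy)-2-hydroxy-3,5,6-trimethylbenzoate F5. Methylation (MeI, K2CO3, DMF, 50 °C) gives methyl 4-(benzyloxy)-2-methoxy-3,5,6-trimethylbenzoate F6. Hydrogenolysis (H2, Pd/C, EtOAc) comes back to the route at 10. This also covers an incomplete debenzylation in step 5.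

Step 6 (a doubly ortho-substituted acid meeting a doubly ortho-substituted phenol, with free OH and CHO present). The fallback sets out from 7 and replaces the mixed anhydride by a quinoketene. Acetone with TFAA/TFA gives the acetonide 7-hydroxy-2,2,5,8-tetramethyl-4-oxo-4H-1,3-benzodioxine-6-carbaldehyde F7. Irradiation at 300 nm in CH2Cl2 with 10 (or heating in xylene) expels acetone and the quinoketene is trapped by the phenol, which comes back to the route at 11.

**Further compounds**
F1 | step 1 | methyl 5-bromo-2,4-dihydroxy-3,6-dimethylbenzoate | COC(=O)c1c(C)c(Br)c(O)c(C)c1O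
F2 | step 1 | methyl 5-bromo-2,4-bis(methoxymethoxy)-3,6-dimethylbenzoate | COC(=O)c1c(C)c(Br)c(OCOC)c(C)c1OCOC
F3 | step 1 | methyl 2,4-bis(methoxymethoxy)-3,6-dimethyl-5-(nitromethyl)benzoate | COC(=O)c1c(C)c(C[N+](=O)[O-])c(OCOC)c(C)c1OCOC
F4 | step 4 | methyl 2,4-dihydroxy-3,5,6-trimethylbenzoate | COC(=O)c1c(C)c(C)c(O)c(C)c1O
F5 | step 4 | methyl 4-(benzyloxy)-2-hydroxy-3,5,6-trimethylbenzoate | COC(=O)c1c(C)c(C)c(OCc2ccccc2)c(C)c1O
F6 | step 4 | methyl 4-(benzyloxy)-2-methoxy-3,5,6-trimethylbenzoate | COC(=O)c1c(C)c(C)c(OCc2ccccc2)c(C)c1OC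
F7 | step 6 | 7-hydroxy-2,2,5,8-tetramethyl-4-oxo-4H-1,3-benzodioxine-6-carbaldehyde | CC1(C)OC(=O)c2c(C)c(C=O)c(O)c(C)c2O1
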